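- A peak read off a run is a trap: L in the zeta flask reads 29.2% at 4.00 h but has fallen to 25.2% at 15.0 h, and the new flasks are asked about at 20 h, later than any reading.

| flask | Q | remark | time |
|---|---|---|---|
| zeta | 0.58 M | run made earlier |  |
| beta | 1.8 M | run made earlier |  |
| Monday's | 0.40 M |  | 20 h |
| Sunday's | 1.5 M |  | 20 h |
| Tuesday's | 0.71 M |  | 20 h |
| Friday's | 1.0 M |  | 20 h |

| zeta: time / h | zeta: L / % | beta: time / h | beta: L / % |
|---|---|---|---|
| 1.00 | 20.4 | 1.33 | 14.4 |
| 2.00 | 26.4 | 4.00 | 15.3 |
| 4.00 | 29.2 | 6.00 | 15.9 |
| 8.00 | 29.1 | 10.0 | 14.0 |
| 15.0 | 25.2 | 15.0 | 12.6 |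

(readings scatter by 0.5 percentage points)

- all flasks from highest to lowest amount of L, in percent of the Q charged, at 20 h (Monday's / Sunday's / Tuesday's / Friday's)
- the amount of L, in percent of the Q charged of the flask you put first, at 20 h
- the amount of L, in percent of the Q charged of the flask you put last, at 20 h

- a reading or a percentage of L counts all its forms, free or not

- Time is the first setting. By hand, a share that fades by a steady fraction per hour loses the same factor over equal stretches. Read as such a fade, the last two zeta readings give 0.0206 h⁻¹, so the stretch up to 20 h keeps 0.902 of the share, and the zeta flask is reckoned at about 22.7%.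
- The charge is the second setting. By hand, if ring closure takes one Q and a side path takes two, a heavier charge favours the side path and leaves a smaller share of L. The readings lean that way: at 15.0 h, the beta flask, charged 3.10 times as heavily, reads 12.6% of L, half of the zeta flask's reading of 25.2%.
- Those two readings give 0.612. This is the charge exponent, the fall in ln(share) per step in ln(charge) at one time, an apparent order in the charge. It is a reading, and carries the scatter of 0.5 percentage points in both shares.
- This text's own reckoning takes the same fade in every flask and scales the zeta share by the inverse charge ratio raised to the exponent. That gives 28.5% for Monday's, 20.1% for Tuesday's, 16.3% for Friday's and 12.7% for Sunday's.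
- The forecast gives Monday's > Tuesday's > Friday's > Sunday's, with 27.8% and 12.9%, on this ground: “The readings fit a ring closure of Q, first order, competing with a bimolecular side reaction of Q, followed by slow loss of L.” Its order is the same as this text's, but its top lies below this text's 28.5% and its low above this text's 12.7%.
- The flasks give Monday's > Tuesday's > Friday's > Sunday's, with 25.6% and 12.3%.

    Q → L (k = 0.415 h⁻¹)
    2 Q → J (k = 1.03 L mol⁻¹ h⁻¹)
    Q + J → E (k = 2.08 L mol⁻¹ h⁻¹)
    J → G (k = 0.0378 h⁻¹)
    L ⇌ D (K = 2.50, k = 0.0942 h⁻¹)
    Q + L ⇌ Z, settled at all times (K = 34.0 L mol⁻¹)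
    Q → X (k = 8.28 × 10⁻⁵ h⁻¹)

- At 20 h, E holds 56.6% of the charge in Sunday's flask and 24.9% in Monday's. The exponent 0.612 puts Sunday's share of L at 0.445 of Monday's, and the two flasks stand at 0.480. For the neighbour like Monday's but charged with 0.10 M of Q, the exponent gives 59.7% of L at 20 h, and that flask holds 34.3%.

All runs stem from a simulated flask with constants of no real substance, and the scatter is random.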